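**Retrosynthetic overview**
1. The target comes from its tri-O-benzyl ether by global hydrogenolysis. That ether comes from a syn-aldol imide by reductive removal of the auxiliary, which creates the C9 carbinol.
2. Key C7–C8 disconnection: an intermolecular boron-mediated Evans syn-aldol joins O-benzylsyringaldehyde to an (R)-4-benzyloxazolidinone aryloxyacetimide. It sets 7S and 8S (threo) together.
3. The C8–O–aryl unit comes from Williamson alkylation of the ring B phenol with ethyl bromoacetate, followed by saponification and N-acylation.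
4. The ring B side chain (aryl–C7' bond) comes from copper-catalysed opening of (S)-benzyl glycidyl ether by the aryl Grignard of MOM-protected 4-bromosyringol. The 8'S centre comes from the chiral pool.
5. No ring is formed at any stage. Ring A is bought as syringaldehyde, ring B as syringol, and the oxazolidinone ring is bought and recovered.

Assumption: the SMILES is taken as authoritative. It decodes to 7S,8S (threo) in the glycerol chain and 8'S in the dihydroxypropyl chain.

**Step 1**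
Reactants: 1 syringaldehyde (4-hydroxy-3,5-dimethoxybenzaldehyde)
Product: 2 4-(benzyloxy)-3,5-dimethoxybenzaldehyde
Conditions: BnBr (1.2 equiv), K2CO3 (2 equiv), DMF, 60 °C
Reagents that add atoms: benzyl bromide, BrCc1ccccc1
Why: Williamson ether synthesis, in which carbonate fully deprotonates the acidic para-formyl phenol and benzyl bromide is an unhindered SN2 partner, so the flanking methoxy groups only slow the alkylation.

**Step 2**
Reactants: 3 2,6-dimethoxyphenol (syringol)
Product: 4 4-bromo-2,6-dimethoxyphenol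
Conditions: NBS (1.0 equiv), NaH (1 mol %), CHCl3/MeOH (100:1), −45 °C → reflux
Reagents that add atoms: N-bromosuccinimide, O=C1CCC(=O)N1Br
Why: Electrophilic aromatic bromination, in which the trace of phenoxide is attacked para to oxygen (both ortho positions are blocked) to give a 4-bromodienone that tautomerises on warming, which avoids attack at the methoxy-activated C3.

**Step 3**
Reactants: 4 4-bromo-2,6-dimethoxyphenol
Product: 5 5-bromo-1,3-dimethoxy-2-(methoxymethoxy)benzene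
Conditions: MOMCl (1.5 equiv), iPr2NEt (2 equiv), CH2Cl2, 0 °C → rt
Reagents that add atoms: chloromethyl methyl ether, COCCl
Why: O-alkylation of the phenol by the very reactive oxocarbenium-type electrophile (MOM acetal formation) removes the acidic proton and gives a group that survives organomagnesium chemistry and NaH.

**Step 4**
Reactants: 5 5-bromo-1,3-dimethoxy-2-(methoxymethoxy)benzene; 6 (S)-benzyl glycidyl ether
Product: 8 (2S)-1-(benzyloxy)-3-[3,5-dimethoxy-4-(methoxymethoxy)phenyl]propan-2-ol, via arylmagnesium bromide 7 (not isolated)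
Conditions: Mg, I2 (cat.), THF, reflux; then CuI (10 mol %), 6 (0.85 equiv), THF, −30 → 0 °C; sat. aq. NH4Cl
Reagents that add atoms: none
Why: Grignard formation followed by copper-catalysed SN2 epoxide opening at the unsubstituted terminus leaves the C–O bond at the stereocentre untouched, so the S centre of 6 becomes 8'S unchanged.

**Step 5**
Reactants: 8 (2S)-1-(benzyloxy)-3-[3,5-dimethoxy-4-(methoxymethoxy)phenyl]propan-2-ol
Product: 10 5-[(2S)-2,3-bis(benzyloxy)propyl]-1,3-dimethoxy-2-(methoxymethoxy)benzene, via sodium alkoxide 9 (not isolated)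
Conditions: NaH (1.5 equiv), THF/DMF, 0 °C; then BnBr (1.3 equiv), Bu4NI (5 mol %), rt
Reagents that add atoms: benzyl bromide, BrCc1ccccc1
Why: Williamson benzylation of the only free hydroxyl takes place at oxygen, so the carbinol configuration is retained, and the MOM and benzyl ethers are inert to NaH.

**Step 6**
Reactants: 10 5-[(2S)-2,3-bis(benzyloxy)propyl]-1,3-dimethoxy-2-(methoxymethoxy)benzene
Product: 11 4-[(2S)-2,3-bis(benzyloxy)propyl]-2,6-dimethoxyphenol
Conditions: conc. HCl (cat.), MeOH, 50 °C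
Reagents that add atoms: none
Why: Acid-catalysed transacetalisation with methanol cleaves the aryl MOM acetal selectively, because benzyl and methyl ethers are stable to dilute acid and no acid-labile stereocentre is present yet.

**Step 7**
Reactants: 11 4-[(2S)-2,3-bis(benzyloxy)propyl]-2,6-dimethoxyphenol; 12 ethyl bromoacetate
Product: 13 ethyl {4-[(2S)-2,3-bis(benzyloxy)propyl]-2,6-dimethoxyphenoxy}acetate
Conditions: K2CO3 (2 equiv), acetone, reflux
Reagents that add atoms: none
Why: Williamson ether synthesis with an activated primary α-halo ester, which alkylates even 2,6-disubstituted phenoxides cleanly and installs the future C8–C9 unit on the ring B oxygen.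

**Step 8**
Reactants: 13 ethyl {4-[(2S)-2,3-bis(benzyloxy)propyl]-2,6-dimethoxyphenoxy}acetate
Product: 14 {4-[(2S)-2,3-bis(benzyloxy)propyl]-2,6-dimethoxyphenoxy}acetic acid
Conditions: LiOH (3 equiv), THF/H2O (3:1), rt; then 1 M HCl to pH 2–3
Reagents that add atoms: lithium hydroxide, [Li+].[OH-]
Why: Saponification of an unhindered, inductively activated ester by acyl–oxygen cleavage, with all ethers inert to hydroxide.

**Step 9**
Reactants: 14 {4-[(2S)-2,3-bis(benzyloxy)propyl]-2,6-dimethoxyphenoxy}acetic acid; 15 (R)-4-benzyl-1,3-oxazolidin-2-one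
Product: 17 (4R)-4-benzyl-3-({4-[(2S)-2,3-bis(benzyloxy)propyl]-2,6-dimethoxyphenoxy}acetyl)-1,3-oxazolidin-2-one, via mixed pivalic anhydride 16 (not isolated)
Conditions: PivCl (1.05 equiv), Et3N (2.5 equiv), THF, −20 °C; then LiCl (1.2 equiv), 15 (1.0 equiv), −20 °C → rt
Reagents that add atoms: none
Why: Mixed-anhydride N-acylation, in which the LiCl/Et3N-activated oxazolidinone attacks the open aryloxyacetyl carbonyl rather than the tert-butyl-shielded one, and no stereocentre takes part.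

**Step 10**
Reactants: 17 (4R)-4-benzyl-3-({4-[(2S)-2,3-bis(benzyloxy)propyl]-2,6-dimethoxyphenoxy}acetyl)-1,3-oxazolidin-2-one; 2 4-(benzyloxy)-3,5-dimethoxybenzaldehyde
Product: 20 (4R)-4-benzyl-3-[(2R,3S)-3-[4-(benzyloxy)-3,5-dimethoxyphenyl]-2-{4-[(2S)-2,3-bis(benzyloxy)propyl]-2,6-dimethoxyphenoxy}-3-hydroxypropanoyl]-1,3-oxazolidin-2-one, via Z-boron enolate 18 (not isolated), via boron aldolate 19 (not isolated)
Conditions: Bu2BOTf (1.2 equiv), Et3N (1.4 equiv), CH2Cl2, −78 → 0 °C; 2 (1.2 equiv), −78 → 0 °C; then pH 7 buffer, MeOH, 30% H2O2, 0 °C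
Reagents that add atoms: none
Why: Evans syn-aldol, in which the Z-boron enolate reacts through a closed Zimmerman–Traxler chair on the face away from the auxiliary benzyl group, so the R auxiliary delivers the 2R,3S syn adduct that corresponds to 8S and 7S of the target after reduction.

**Step 11**
Reactants: 20 the syn-aldol imide
Product: 21 (1S,2S)-1-[4-(benzyloxy)-3,5-dimethoxyphenyl]-2-{4-[(2S)-2,3-bis(benzyloxy)propyl]-2,6-dimethoxyphenoxy}propane-1,3-diol
Conditions: LiBH4 (2.5 equiv), H2O (2.5 equiv), Et2O/THF, 0 °C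
Reagents that add atoms: none
Why: Reductive cleavage of the N-acyloxazolidinone, in which hydride attacks the exocyclic carbonyl (made more electrophilic by the α-aryloxy group) and the transient aldehyde is reduced at once at 0 °C, so C8 does not epimerise, its descriptor changing from R to S only by priority rules.

**Step 12**
Reactants: 21 the tri-O-benzyl diol
Product: 22 (1S,2S)-2-{4-[(2S)-2,3-dihydroxypropyl]-2,6-dimethoxyphenoxy}-1-(4-hydroxy-3,5-dimethoxyphenyl)propane-1,3-diol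
Conditions: H2 (1 atm), 10% Pd/C, EtOAc/EtOH (1:1), rt, stopped after uptake of 3 equiv H2
Reagents that add atoms: none
Why: Catalytic hydrogenolysis of one aryl and two alkyl benzyl ethers in a neutral medium is much faster than cleavage of the free secondary benzylic alcohol, and the absence of acid keeps the ionisable C7 centre intact.

**Compound list**
1 | syringaldehyde (4-hydroxy-3,5-dimethoxybenzaldehyde) | COc1cc(C=O)cc(OC)c1O | starting material
2 | 4-(benzyloxy)-3,5-dimethoxybenzaldehyde | COc1cc(C=O)cc(OC)c1OCc1ccccc1 | intermediate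
3 | 2,6-dimethoxyphenol (syringol) | COc1cccc(OC)c1O | starting material
4 | 4-bromo-2,6-dimethoxyphenol | COc1cc(Br)cc(OC)c1O | intermediate
5 | 5-bromo-1,3-dimethoxy-2-(methoxymethoxy)benzene | COCOc1c(OC)cc(Br)cc1OC | intermediate
6 | (S)-benzyl glycidyl ether | C1[C@H](O1)COCc2ccccc2 | starting material
7 | [3,5-dimethoxy-4-(methoxymethoxy)phenyl]magnesium bromide (formed in the flask) | COCOc1c(OC)cc([Mg]Br)cc1OC | intermediate
8 | (2S)-1-(benzyloxy)-3-[3,5-dimethoxy-4-(methoxymethoxy)phenyl]propan-2-ol | COCOc1c(OC)cc(C[C@H](O)COCc2ccccc2)cc1OC | intermediate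
9 | sodium alkoxide of 8 (formed in the flask) | COCOc1c(OC)cc(C[C@H]([O-])COCc2ccccc2)cc1OC.[Na+] | intermediate
10 | 5-[(2S)-2,3-bis(benzyloxy)propyl]-1,3-dimethoxy-2-(methoxymethoxy)benzene | COCOc1c(OC)cc(C[C@H](OCc2ccccc2)COCc2ccccc2)cc1OC | intermediate
11 | 4-[(2S)-2,3-bis(benzyloxy)propyl]-2,6-dimethoxyphenol | COc1cc(C[C@H](OCc2ccccc2)COCc2ccccc2)cc(OC)c1O | intermediate
12 | ethyl bromoacetate | CCOC(=O)CBr | starting material
13 | ethyl {4-[(2S)-2,3-bis(benzyloxy)propyl]-2,6-dimethoxyphenoxy}acetate | CCOC(=O)COc1c(OC)cc(C[C@H](OCc2ccccc2)COCc2ccccc2)cc1OC | intermediate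
14 | {4-[(2S)-2,3-bis(benzyloxy)propyl]-2,6-dimethoxyphenoxy}acetic acid | OC(=O)COc1c(OC)cc(C[C@H](OCc2ccccc2)COCc2ccccc2)cc1OC | intermediate
15 | (R)-4-benzyl-1,3-oxazolidin-2-one | O=C1N[C@H](Cc2ccccc2)CO1 | starting material
16 | mixed anhydride of 14 with pivalic acid (formed in the flask) | CC(C)(C)C(=O)OC(=O)COc1c(OC)cc(C[C@H](OCc2ccccc2)COCc2ccccc2)cc1OC | intermediate
17 | (4R)-4-benzyl-3-({4-[(2S)-2,3-bis(benzyloxy)propyl]-2,6-dimethoxyphenoxy}acetyl)-1,3-oxazolidin-2-one | O=C(COc1c(OC)cc(C[C@H](OCc2ccccc2)COCc2ccccc2)cc1OC)N1[C@H](Cc2ccccc2)COC1=O | intermediate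
18 | (Z)-dibutylboron enolate of 17, O–B and O–aryl cis (formed in the flask) | CCCCB(CCCC)O/C(=C\Oc1c(OC)cc(C[C@H](OCc2ccccc2)COCc2ccccc2)cc1OC)N1[C@H](Cc2ccccc2)COC1=O | intermediate
19 | dibutylboron aldolate, the 3-O-BBu2 derivative of 20 (formed in the flask) | COc1cc([C@H](OB(CCCC)CCCC)[C@H](C(=O)N2[C@H](Cc3ccccc3)COC2=O)Oc2c(OC)cc(C[C@H](OCc3ccccc3)COCc3ccccc3)cc2OC)cc(OC)c1OCc1ccccc1 | intermediate
20 | (4R)-4-benzyl-3-[(2R,3S)-3-[4-(benzyloxy)-3,5-dimethoxyphenyl]-2-{4-[(2S)-2,3-bis(benzyloxy)propyl]-2,6-dimethoxyphenoxy}-3-hydroxypropanoyl]-1,3-oxazolidin-2-one | COc1cc([C@H](O)[C@H](C(=O)N2[C@H](Cc3ccccc3)COC2=O)Oc2c(OC)cc(C[C@H](OCc3ccccc3)COCc3ccccc3)cc2OC)cc(OC)c1OCc1ccccc1 | intermediate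
21 | (1S,2S)-1-[4-(benzyloxy)-3,5-dimethoxyphenyl]-2-{4-[(2S)-2,3-bis(benzyloxy)propyl]-2,6-dimethoxyphenoxy}propane-1,3-diol | COc1cc([C@H](O)[C@H](CO)Oc2c(OC)cc(C[C@H](OCc3ccccc3)COCc3ccccc3)cc2OC)cc(OC)c1OCc1ccccc1 | intermediate
22 | (1S,2S)-2-{4-[(2S)-2,3-dihydroxypropyl]-2,6-dimethoxyphenoxy}-1-(4-hydroxy-3,5-dimethoxyphenyl)propane-1,3-diol (CNP0229130.2) | COc1cc([C@H](O)[C@H](CO)Oc2c(OC)cc(C[C@H](O)CO)cc2OC)cc(OC)c1O | target

**Totals**
Total step count: 12.
Longest linear sequence: 11 steps (3 → 22, steps 2–12). Step 1 is the convergent branch.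

**Three steps most likely to fail**

Step 10. The 2,6-dimethoxyaryloxy group crowds the enolate and 2 is an electron-rich, sluggish aldehyde, so conversion or diastereoselectivity may suffer. The fallback sets out from ester 13 (with aldehyde 2) and comes back to the route at 21.
- The lithium enolate of 13 (LDA, THF, −78 °C) is added to 2 in an auxiliary-free aldol. This gives ethyl 3-[4-(benzyloxy)-3,5-dimethoxyphenyl]-2-{4-[(2S)-2,3-bis(benzyloxy)propyl]-2,6-dimethoxyphenoxy}-3-hydroxypropanoate F1 as a mixture at C2 and C3.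
- Dess–Martin periodinane (CH2Cl2, rt) erases both new centres and gives ethyl 3-[4-(benzyloxy)-3,5-dimethoxyphenyl]-2-{4-[(2S)-2,3-bis(benzyloxy)propyl]-2,6-dimethoxyphenoxy}-3-oxopropanoate F2.
- Asymmetric transfer hydrogenation under dynamic kinetic resolution follows, with RuCl(p-cymene)[(R,R)-TsDPEN] (1 mol %) and HCO2H/Et3N (5:2) at 30 °C. C2 epimerises faster than the ketone is reduced, and the product is the syn ester ethyl (2R,3S)-3-[4-(benzyloxy)-3,5-dimethoxyphenyl]-2-{4-[(2S)-2,3-bis(benzyloxy)propyl]-2,6-dimethoxyphenoxy}-3-hydroxypropanoate F3.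
- LiAlH4 (THF, 0 °C) then reduces the ester to 21.

Step 4. The electron-rich bromide may insert magnesium slowly, and magnesium bromide can open 6 to a bromohydrin. The fallback sets out from 5 and comes back at 8.
- Stille allylation (allyltributylstannane, Pd(PPh3)4 5 mol %, toluene, 100 °C) gives 5-allyl-1,3-dimethoxy-2-(methoxymethoxy)benzene F4.
- mCPBA/NaHCO3 (CH2Cl2, 0 °C) gives rac-2-[3,5-dimethoxy-4-(methoxymethoxy)benzyl]oxirane F5.
- Hydrolytic kinetic resolution uses (S,S)-(salen)Co(OAc) (0.5 mol %, salen = N,N'-bis(3,5-di-tert-butylsalicylidene)cyclohexane-1,2-diamine dianion) and H2O (0.55 equiv). It leaves (2S)-2-[3,5-dimethoxy-4-(methoxymethoxy)benzyl]oxirane F6 unreacted in high ee.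
- The other enantiomer is hydrolysed to (2R)-3-[3,5-dimethoxy-4-(methoxymethoxy)phenyl]propane-1,2-diol F7, which is removed by chromatography.
- BnOH/NaH (DMF, 60 °C) opens F6 at its terminal carbon to give 8.

Step 12. The two alkyl benzyl ethers need longer exposure, during which the electron-rich benzylic C7–OH may be hydrogenolysed. The fallback sets out from 21 and comes back at 22.
- Both free hydroxyls are masked first (TBSOTf, 2,6-lutidine, CH2Cl2, 0 °C). This gives (1S,2S)-1-[4-(benzyloxy)-3,5-dimethoxyphenyl]-2-{4-[(2S)-2,3-bis(benzyloxy)propyl]-2,6-dimethoxyphenoxy}-1,3-bis[(tert-butyldimethylsilyl)oxy]propane F8. Its bulky benzylic silyl ether resists C–O cleavage on palladium.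
- Exhaustive hydrogenolysis (H2, 10% Pd/C, EtOAc) gives 4-[(1S,2S)-1,3-bis[(tert-butyldimethylsilyl)oxy]-2-{4-[(2S)-2,3-dihydroxypropyl]-2,6-dimethoxyphenoxy}propyl]-2,6-dimethoxyphenol F9.
- Buffered fluoride (Bu4NF/AcOH 1:1, THF, 0 °C) then releases 22 without acid or strong base.

**Further compounds**
F1 | step 10 | ethyl 3-[4-(benzyloxy)-3,5-dimethoxyphenyl]-2-{4-[(2S)-2,3-bis(benzyloxy)propyl]-2,6-dimethoxyphenoxy}-3-hydroxypropanoate | COc1cc(C(O)C(C(=O)OCC)Oc2c(OC)cc(C[C@H](OCc3ccccc3)COCc3ccccc3)cc2OC)cc(OC)c1OCc1ccccc1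
F2 | step 10 | ethyl 3-[4-(benzyloxy)-3,5-dimethoxyphenyl]-2-{4-[(2S)-2,3-bis(benzyloxy)propyl]-2,6-dimethoxyphenoxy}-3-oxopropanoate | COc1cc(C(=O)C(C(=O)OCC)Oc2c(OC)cc(C[C@H](OCc3ccccc3)COCc3ccccc3)cc2OC)cc(OC)c1OCc1ccccc1
F3 | step 10 | ethyl (2R,3S)-3-[4-(benzyloxy)-3,5-dimethoxyphenyl]-2-{4-[(2S)-2,3-bis(benzyloxy)propyl]-2,6-dimethoxyphenoxy}-3-hydroxypropanoate | COc1cc([C@H](O)[C@H](C(=O)OCC)Oc2c(OC)cc(C[C@H](OCc3ccccc3)COCc3ccccc3)cc2OC)cc(OC)c1OCc1ccccc1
F4 | step 4 | 5-allyl-1,3-dimethoxy-2-(methoxymethoxy)benzene | C=CCc1cc(OC)c(OCOC)c(OC)c1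
F5 | step 4 | rac-2-[3,5-dimethoxy-4-(methoxymethoxy)benzyl]oxirane | COCOc1c(OC)cc(CC2CO2)cc1OC
F6 | step 4 | (2S)-2-[3,5-dimethoxy-4-(methoxymethoxy)benzyl]oxirane | COCOc1c(OC)cc(C[C@H]2CO2)cc1OC
F7 | step 4 | (2R)-3-[3,5-dimethoxy-4-(methoxymethoxy)phenyl]propane-1,2-diol | COCOc1c(OC)cc(C[C@@H](O)CO)cc1OC
F8 | step 12 | (1S,2S)-1-[4-(benzyloxy)-3,5-dimethoxyphenyl]-2-{4-[(2S)-2,3-bis(benzyloxy)propyl]-2,6-dimethoxyphenoxy}-1,3-bis[(tert-butyldimethylsilyl)oxy]propane | COc1cc([C@H](O[Si](C)(C)C(C)(C)C)[C@H](CO[Si](C)(C)C(C)(C)C)Oc2c(OC)cc(C[C@H](OCc3ccccc3)COCc3ccccc3)cc2OC)cc(OC)c1OCc1ccccc1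
F9 | step 12 | 4-[(1S,2S)-1,3-bis[(tert-butyldimethylsilyl)oxy]-2-{4-[(2S)-2,3-dihydroxypropyl]-2,6-dimethoxyphenoxy}propyl]-2,6-dimethoxyphenol | COc1cc([C@H](O[Si](C)(C)C(C)(C)C)[C@H](CO[Si](C)(C)C(C)(C)C)Oc2c(OC)cc(C[C@H](O)CO)cc2OC)cc(OC)c1O
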